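The ten-membered carbocycle is opened at C9–C10. C9 is a secondary carbinol bonded to C10, the α-carbon of the C1=C10 enoate that carries the C14 methyl ester, so this bond is the union of a C10 alkenyl metal with a C9 aldehyde. One intramolecular Nozaki–Hiyama–Kishi addition closes the C1–C10 ring, transfers the geometry of a (Z)-α-iodoenoate into the ring-cis C1=C10 bond and creates the C9 stereocentre beside C8. Its substrate is a trans-4,5-disubstituted α-methylene-γ-butyrolactone (O–C6, C7, C11–C13): the C7 branch is an α-silyloxy aldehyde (C8, C9) and the C6 branch is the (4E)-C5–C1 chain ending in the iodoenoate.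

Key step: step 12

Remark: germacrane numbering is used throughout (C14 = ester carbon on C10, C15 = methyl on C4); O8 is carried through the ring closure as a triethylsilyl (TES) ether, so that the C9 aldehyde can be unmasked directly from a bis-silyl ether and the group later removed under mildly acidic conditions; the ring-cis C1=C10 bond is E by the CIP rules (C14 outranks C9), and the CIP letter at C7 is R instead of S in 15 and 23 only because a free hydroxyl on C8 lowers the rank of that branch.

Step 1
Reactants: 1 geranyl acetate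
Product: 2 (2E)-5-(3,3-dimethyloxiran-2-yl)-3-methylpent-2-en-1-yl acetate (6,7-epoxygeranyl acetate, racemic epoxide)
Conditions: mCPBA, CH2Cl2, 0 °C
Reagents that add atoms: mCPBA (3-chloroperoxybenzoic acid), OOC(=O)c1cccc(Cl)c1
Why: Prilezhaev epoxidation: the peracid selects the remote, electron-rich trisubstituted C6=C7 olefin of geranyl acetate because the C2=C3 olefin is deactivated by the allylic acetoxy group, and the new epoxide stereocentre is formed as a racemate that is excised in step 2.

Step 2
Reactants: 2 6,7-epoxygeranyl acetate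
Product: 4 (2E)-3-methyl-6-oxohex-2-en-1-yl acetate, via 6,7-diol 3 (not isolated)
Conditions: H5IO6, THF/H2O, 0 °C → rt
Reagents that add atoms: none
Why: Acid-mediated hydrolysis of the epoxide to diol 3 and glycol cleavage by periodic acid in the same flask release acetone and the aldehyde that becomes C1, leaving the (E)-trisubstituted olefin (future C4=C5, methyl C15) untouched.

Step 3
Reactants: 4 (2E)-3-methyl-6-oxohex-2-en-1-yl acetate
Product: 5 methyl (2Z,6E)-8-acetoxy-2-iodo-6-methylocta-2,6-dienoate
Conditions: Ph3P=CHCO2Me, NIS, CH2Cl2, −20 °C; then 4, K2CO3, −20 °C → rt, dark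
Reagents that add atoms: methyl (triphenyl-λ5-phosphanylidene)acetate, COC(=O)C=P(c1ccccc1)(c1ccccc1)c1ccccc1; N-iodosuccinimide (NIS), O=C1CCC(=O)N1I
Why: Wittig olefination with an α-iodinated stabilised ylide (iodo-Wittig): NIS iodinates the ylide in the flask and the iodo ylide then places the alkyl chain trans to the ester as stabilised ylides do, so C2 and iodine are cis, the (Z)-α-iodoenoate geometry.

Step 4
Reactants: 5 methyl (2Z,6E)-8-acetoxy-2-iodo-6-methylocta-2,6-dienoate
Product: 6 methyl (2Z,6E)-8-hydroxy-2-iodo-6-methylocta-2,6-dienoate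
Conditions: K2CO3 (cat.), MeOH, 0 °C
Reagents that add atoms: none
Why: Base-catalysed transesterification with methanol removes the allylic acetate, while the methyl ester is degenerate toward methoxide and the β-alkyl α-iodoenoate is a poor Michael acceptor at 0 °C.

Step 5
Reactants: 6 methyl (2Z,6E)-8-hydroxy-2-iodo-6-methylocta-2,6-dienoate
Product: 7 methyl (2Z,6E)-2-iodo-6-methyl-8-oxoocta-2,6-dienoate
Conditions: MnO2, CH2Cl2, rt
Reagents that add atoms: none
Why: MnO2 oxidation is selective for the allylic alcohol and should give the β,β-disubstituted enal (aldehyde carbon = C6) without isomerising the C4=C5 bond.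

Step 6
Reactants: 8 (R)-2,3-O-isopropylideneglyceraldehyde; 9 methyl acrylate
Product: 10 methyl 2-{[(4R)-2,2-dimethyl-1,3-dioxolan-4-yl](hydroxy)methyl}prop-2-enoate (both carbinol epimers)
Conditions: DABCO (1,4-diazabicyclo[2.2.2]octane), 1,4-dioxane/H2O, rt
Reagents that add atoms: none
Why: Morita–Baylis–Hillman reaction: the DABCO–acrylate zwitterion adds to the aldehyde and eliminates the amine, the carbinol forming as an epimer mixture that is inconsequential because this carbon (future C7) becomes sp2 in step 7, while the dioxolane stereocentre (future C8) is carried through unchanged.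

Step 7
Reactants: 10 methyl 2-{[(4R)-2,2-dimethyl-1,3-dioxolan-4-yl](hydroxy)methyl}prop-2-enoate
Product: 11 methyl (2Z)-2-(bromomethyl)-3-[(4S)-2,2-dimethyl-1,3-dioxolan-4-yl]prop-2-enoate
Conditions: NBS, Me2S, CH2Cl2, 0 °C → rt
Reagents that add atoms: N-bromosuccinimide (NBS), O=C1CCC(=O)N1Br
Why: Activation of the hydroxyl as an alkoxysulfonium salt (Corey–Kim-type NBS/Me2S reagent) and SN2' attack of bromide convert both carbinol epimers into the more stable (2Z)-2-(bromomethyl)alkenoate under non-acidic conditions that spare the acetonide.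

Step 8
Reactants: 7 methyl (2Z,6E)-2-iodo-6-methyl-8-oxoocta-2,6-dienoate; 11 methyl (2Z)-2-(bromomethyl)-3-[(4S)-2,2-dimethyl-1,3-dioxolan-4-yl]prop-2-enoate
Product: 14 methyl (2Z,6E)-7-{(2R,3S)-3-[(4S)-2,2-dimethyl-1,3-dioxolan-4-yl]-4-methylidene-5-oxooxolan-2-yl}-2-iodo-6-methylhepta-2,6-dienoate, via allylchromium reagent 12 (not isolated), via chromium alkoxide 13 (not isolated)
Conditions: CrCl2 (nickel-free), THF, 0 °C → rt; aq. NH4Cl
Reagents that add atoms: none
Why: Nozaki–Hiyama-type 2-(alkoxycarbonyl)allylation with lactonisation in the flask: nickel-free CrCl2 converts the allylic bromide, and not the alkenyl iodide, into the equilibrating allylchromium 12, which adds through its γ-carbon (C7) to the aldehyde in a chair transition state having the aldehyde substituent and C8 both equatorial, so that C6 and C7 are set anti (trans lactone after 5-exo-trig acyl substitution by alkoxide 13), while allylic 1,3-strain holds C8–H in the plane of C7=C11 and the aldehyde is expected to bond to C7 anti to the C8–C9 bond (the larger, σ-donating substituent, C8–O lying outside), which gives 6R,7S relative to the 8S centre from the chiral pool.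

Step 9
Reactants: 14 lactone acetonide
Product: 15 methyl (2Z,6E)-7-{(2R,3R)-3-[(1S)-1,2-dihydroxyethyl]-4-methylidene-5-oxooxolan-2-yl}-2-iodo-6-methylhepta-2,6-dienoate
Conditions: AcOH/H2O (4:1), 40 °C
Reagents that add atoms: none
Why: Acid-catalysed hydrolysis of the terminal isopropylidene ketal in aqueous acetic acid frees the 8,9-diol under conditions too mild to transpose the lactone to O8 or to ionise the allylic C6–O bond, and no stereocentre is touched.

Step 10
Reactants: 15 8,9-diol
Product: 16 methyl (2Z,6E)-7-{(2R,3S)-3-[(1S)-1,2-bis(triethylsilyloxy)ethyl]-4-methylidene-5-oxooxolan-2-yl}-2-iodo-6-methylhepta-2,6-dienoate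
Conditions: TESOTf, 2,6-lutidine, CH2Cl2, −78 °C
Reagents that add atoms: triethylsilyl trifluoromethanesulfonate (TESOTf), CC[Si](CC)(CC)OS(=O)(=O)C(F)(F)F
Why: Silylation of both hydroxyls by TESOTf in the presence of the non-nucleophilic base 2,6-lutidine at −78 °C avoids conjugate addition of an amine to the α-methylene lactone.

Step 11
Reactants: 16 bis-TES ether
Product: 18 methyl (2Z,6E)-2-iodo-6-methyl-7-{(2R,3S)-4-methylidene-5-oxo-3-[(1S)-2-oxo-1-(triethylsilyloxy)ethyl]oxolan-2-yl}hepta-2,6-dienoate, via alkoxysulfonium chloride 17 (not isolated)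
Conditions: (COCl)2, DMSO, CH2Cl2, −78 → −40 °C; then Et3N, −78 → −20 °C
Reagents that add atoms: none
Why: Swern oxidation applied directly to a primary triethylsilyl ether: the chlorosulfonium reagent exchanges the less hindered primary O–Si bond to give alkoxysulfonium salt 17, which Et3N fragments to the C9 aldehyde while the secondary TES ether on C8 remains, the low temperature protecting the C8 stereocentre of the α-silyloxy aldehyde from epimerisation.

Step 12
Reactants: 18 lactone aldehyde bearing the (Z)-α-iodoenoate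
Product: 21 methyl (1(10)E,4E,6R,7S,8S,9S)-9-hydroxy-8-(triethylsilyloxy)germacra-1(10),4,11(13)-trien-12,6-olid-14-oate, via alkenylchromium 19 (not isolated), via chromium alkoxide 20 (not isolated)
Conditions: CrCl2 (excess), NiCl2 (cat.), DMSO, rt, slow addition of 18 to 2 mM final concentration; aq. NH4Cl
Reagents that add atoms: none
Why: CrCl2 reduces NiCl2 to zerovalent nickel, which inserts into the C10–I bond of 18; transmetalation gives the trivalent alkenylchromium 19 with retention of olefin geometry, and its carbonyl addition to the C9 aldehyde gives alkoxide 20 (Nozaki–Hiyama–Kishi reaction, in its established macrocyclising use of alkenyl iodides for medium rings). The C1–C10 carbocycle closes by a 10-exo-trig 1,2-addition that forms C9–C10, and slow addition at high dilution favours it over intermolecular coupling. Because C2 and the metal are cis on C1=C10, C2 and C9 end cis (the ring-cis enoate of the target), and the organochromium is chemoselective for the aldehyde over the two esters and the exo-methylene lactone. The new C9 stereocentre must arise from attack on the Si face (9S, 8,9-syn), and it is controlled by the C8 silyloxy centre acting within the ring: C10 approaches anti to the C8–O bond while the chromium-bound oxygen takes the peripheral pseudo-equatorial site away from C7 and the lactone, the arrangement that maps onto the melampolide conformation with H8 and H9 anti. An open-chain Felkin–Anh analysis of the same α-silyloxy aldehyde would favour 9R, so this ring constraint, helped by the modest size of the TES group, is what the selectivity depends on.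

Step 13
Reactants: 21 macrocyclic 9-alcohol
Product: 22 methyl (1(10)E,4E,6R,7S,8S,9S)-9-acetoxy-8-(triethylsilyloxy)germacra-1(10),4,11(13)-trien-12,6-olid-14-oate
Conditions: Ac2O, pyridine, DMAP (4-dimethylaminopyridine, cat.), CH2Cl2, 0 °C → rt
Reagents that add atoms: acetic anhydride, CC(=O)OC(C)=O
Why: DMAP-catalysed acylation of the secondary allylic C9 hydroxyl proceeds with retention because only the O–H bond reacts, and the weakly basic medium does not promote O8-to-O9 silyl migration.

Step 14
Reactants: 22 9-acetate 8-TES ether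
Product: 23 methyl (1(10)E,4E,6R,7R,8S,9S)-9-acetoxy-8-hydroxygermacra-1(10),4,11(13)-trien-12,6-olid-14-oate
Conditions: HF·pyridine, pyridine, THF, 0 °C
Reagents that add atoms: none
Why: Fluoride-assisted cleavage of the Si–O bond by buffered HF·pyridine removes the TES group under mildly acidic conditions in which the C9 acetate cannot migrate to O8 through an alkoxide.

Step 15
Reactants: 24 ethyl 2-(hydroxymethyl)prop-2-enoate
Product: 25 ethyl 2-{[(tert-butyldimethylsilyl)oxy]methyl}prop-2-enoate
Conditions: TBSCl, imidazole, CH2Cl2, 0 °C → rt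
Reagents that add atoms: tert-butyldimethylsilyl chloride (TBSCl), CC(C)(C)[Si](C)(C)Cl
Why: Silyl ether formation at the primary allylic hydroxyl masks it for the later acylation.

Step 16
Reactants: 25 ethyl 2-{[(tert-butyldimethylsilyl)oxy]methyl}prop-2-enoate
Product: 27 2-{[(tert-butyldimethylsilyl)oxy]methyl}prop-2-enoic acid, via lithium carboxylate 26 (not isolated)
Conditions: LiOH·H2O, THF/H2O, 0 °C → rt; then 1 M HCl to pH 4, 0 °C
Reagents that add atoms: LiOH, [Li+].[OH-]
Why: Saponification of the ethyl ester by LiOH gives carboxylate 26, and careful acidification to pH 4 liberates the acid without cleaving the TBS ether.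

Step 17
Reactants: 23 9-acetoxy-8-hydroxy melampolide; 27 2-{[(tert-butyldimethylsilyl)oxy]methyl}prop-2-enoic acid
Product: 28 methyl (1(10)E,4E,6R,7S,8S,9S)-9-acetoxy-8-[(2-{[(tert-butyldimethylsilyl)oxy]methyl}prop-2-enoyl)oxy]germacra-1(10),4,11(13)-trien-12,6-olid-14-oate
Conditions: DCC (N,N'-dicyclohexylcarbodiimide), DMAP (cat.), CH2Cl2, 0 °C → rt
Reagents that add atoms: none
Why: Steglich esterification: the carbodiimide-activated acid is transferred by DMAP to the C8 hydroxyl with retention at C8, and the low temperature together with an excess of activated acid lets acylation outrun base-induced O9-to-O8 acetyl migration.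

Step 18
Reactants: 28 silyl-protected target
Product: 29 CNP0291058.1, methyl (1(10)E,4E,6R,7S,8S,9S)-9-acetoxy-8-{[2-(hydroxymethyl)prop-2-enoyl]oxy}germacra-1(10),4,11(13)-trien-12,6-olid-14-oate
Conditions: HF·pyridine, pyridine, THF, 0 °C → rt
Reagents that add atoms: none
Why: HF·pyridine cleaves the primary TBS ether by fluoride attack at silicon without touching the acetate, the acrylate ester, the methyl ester or the α-methylene lactone, and should give the target.

Compound list
1 | geranyl acetate, (2E)-3,7-dimethylocta-2,6-dien-1-yl acetate | CC(=O)OC/C=C(\C)CCC=C(C)C | starting material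
2 | 6,7-epoxygeranyl acetate (racemic epoxide) | CC(=O)OC/C=C(\C)CCC1OC1(C)C | intermediate
3 | (2E)-6,7-dihydroxy-3,7-dimethyloct-2-en-1-yl acetate (racemic) | CC(=O)OC/C=C(\C)CCC(O)C(C)(C)O | intermediate (not isolated)
4 | (2E)-3-methyl-6-oxohex-2-en-1-yl acetate | CC(=O)OC/C=C(\C)CCC=O | intermediate
5 | methyl (2Z,6E)-8-acetoxy-2-iodo-6-methylocta-2,6-dienoate | CC(=O)OC/C=C(\C)CC/C=C(\I)C(=O)OC | intermediate
6 | methyl (2Z,6E)-8-hydroxy-2-iodo-6-methylocta-2,6-dienoate | OC/C=C(\C)CC/C=C(\I)C(=O)OC | intermediate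
7 | methyl (2Z,6E)-2-iodo-6-methyl-8-oxoocta-2,6-dienoate (C1–C6 enal carrying C10 and C14) | O=C/C=C(\C)CC/C=C(\I)C(=O)OC | intermediate
8 | (R)-2,3-O-isopropylideneglyceraldehyde, (4R)-2,2-dimethyl-1,3-dioxolane-4-carbaldehyde | O=C[C@H]1COC(C)(C)O1 | starting material
9 | methyl acrylate | C=CC(=O)OC | starting material
10 | methyl 2-{[(4R)-2,2-dimethyl-1,3-dioxolan-4-yl](hydroxy)methyl}prop-2-enoate (both carbinol epimers) | C=C(C(=O)OC)C(O)[C@H]1COC(C)(C)O1 | intermediate
11 | methyl (2Z)-2-(bromomethyl)-3-[(4S)-2,2-dimethyl-1,3-dioxolan-4-yl]prop-2-enoate | COC(=O)/C(CBr)=C/[C@H]1COC(C)(C)O1 | intermediate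
12 | allylchromium reagent from 11, dichloro{2-(methoxycarbonyl)-3-[(4S)-2,2-dimethyl-1,3-dioxolan-4-yl]prop-2-en-1-yl}chromium (trivalent chromium, olefin geometry mobile) | COC(=O)C(C[Cr](Cl)Cl)=C[C@H]1COC(C)(C)O1 | intermediate (not isolated)
13 | dichlorochromium alkoxide of the anti homoallylic alcohol from 7 and 12 (6R,7S,8S; open-chain hydroxy diester) | COC(=O)C(=C)[C@@H]([C@H](O[Cr](Cl)Cl)/C=C(\C)CC/C=C(\I)C(=O)OC)[C@H]1COC(C)(C)O1 | intermediate (not isolated)
14 | methyl (2Z,6E)-7-{(2R,3S)-3-[(4S)-2,2-dimethyl-1,3-dioxolan-4-yl]-4-methylidene-5-oxooxolan-2-yl}-2-iodo-6-methylhepta-2,6-dienoate (6R,7S,8S) | CC1(C)OC[C@@H](O1)[C@H]1C(=C)C(=O)O[C@@H]1/C=C(\C)CC/C=C(\I)C(=O)OC | intermediate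
15 | methyl (2Z,6E)-7-{(2R,3R)-3-[(1S)-1,2-dihydroxyethyl]-4-methylidene-5-oxooxolan-2-yl}-2-iodo-6-methylhepta-2,6-dienoate (same spatial arrangement as 14) | OC[C@@H](O)[C@H]1C(=C)C(=O)O[C@@H]1/C=C(\C)CC/C=C(\I)C(=O)OC | intermediate
16 | methyl (2Z,6E)-7-{(2R,3S)-3-[(1S)-1,2-bis(triethylsilyloxy)ethyl]-4-methylidene-5-oxooxolan-2-yl}-2-iodo-6-methylhepta-2,6-dienoate | CC[Si](CC)(CC)OC[C@@H](O[Si](CC)(CC)CC)[C@H]1C(=C)C(=O)O[C@@H]1/C=C(\C)CC/C=C(\I)C(=O)OC | intermediate
17 | dimethyl(alkoxy)sulfonium chloride at O9 of the 8-TES ether | C[S+](C)OC[C@@H](O[Si](CC)(CC)CC)[C@H]1C(=C)C(=O)O[C@@H]1/C=C(\C)CC/C=C(\I)C(=O)OC.[Cl-] | intermediate (not isolated)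
18 | methyl (2Z,6E)-2-iodo-6-methyl-7-{(2R,3S)-4-methylidene-5-oxo-3-[(1S)-2-oxo-1-(triethylsilyloxy)ethyl]oxolan-2-yl}hepta-2,6-dienoate (lactone aldehyde, key-step substrate) | O=C[C@@H](O[Si](CC)(CC)CC)[C@H]1C(=C)C(=O)O[C@@H]1/C=C(\C)CC/C=C(\I)C(=O)OC | intermediate
19 | C10 alkenylchromium dichloride from 18 (trivalent chromium, C2 and Cr cis) | O=C[C@@H](O[Si](CC)(CC)CC)[C@H]1C(=C)C(=O)O[C@@H]1/C=C(\C)CC/C=C(\[Cr](Cl)Cl)C(=O)OC | intermediate (not isolated)
20 | dichlorochromium O9-alkoxide of 21 | CC[Si](CC)(CC)O[C@H]1[C@H]2C(=C)C(=O)O[C@@H]2/C=C(\C)CC/C=C(/C(=O)OC)[C@@H]1O[Cr](Cl)Cl | intermediate (not isolated)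
21 | methyl (1(10)E,4E,6R,7S,8S,9S)-9-hydroxy-8-(triethylsilyloxy)germacra-1(10),4,11(13)-trien-12,6-olid-14-oate (ring-cis C1=C10; key-step product) | CC[Si](CC)(CC)O[C@H]1[C@H]2C(=C)C(=O)O[C@@H]2/C=C(\C)CC/C=C(/C(=O)OC)[C@@H]1O | intermediate
22 | methyl (1(10)E,4E,6R,7S,8S,9S)-9-acetoxy-8-(triethylsilyloxy)germacra-1(10),4,11(13)-trien-12,6-olid-14-oate | CC[Si](CC)(CC)O[C@H]1[C@H]2C(=C)C(=O)O[C@@H]2/C=C(\C)CC/C=C(/C(=O)OC)[C@@H]1OC(C)=O | intermediate
23 | methyl (1(10)E,4E,6R,7R,8S,9S)-9-acetoxy-8-hydroxygermacra-1(10),4,11(13)-trien-12,6-olid-14-oate | O[C@H]1[C@H]2C(=C)C(=O)O[C@@H]2/C=C(\C)CC/C=C(/C(=O)OC)[C@@H]1OC(C)=O | intermediate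
24 | ethyl 2-(hydroxymethyl)prop-2-enoate | C=C(CO)C(=O)OCC | starting material
25 | ethyl 2-{[(tert-butyldimethylsilyl)oxy]methyl}prop-2-enoate | C=C(CO[Si](C)(C)C(C)(C)C)C(=O)OCC | intermediate
26 | lithium 2-{[(tert-butyldimethylsilyl)oxy]methyl}prop-2-enoate | [Li+].[O-]C(=O)C(=C)CO[Si](C)(C)C(C)(C)C | intermediate (not isolated)
27 | 2-{[(tert-butyldimethylsilyl)oxy]methyl}prop-2-enoic acid | C=C(CO[Si](C)(C)C(C)(C)C)C(=O)O | intermediate
28 | methyl (1(10)E,4E,6R,7S,8S,9S)-9-acetoxy-8-[(2-{[(tert-butyldimethylsilyl)oxy]methyl}prop-2-enoyl)oxy]germacra-1(10),4,11(13)-trien-12,6-olid-14-oate | C=C(CO[Si](C)(C)C(C)(C)C)C(=O)O[C@H]1[C@H]2C(=C)C(=O)O[C@@H]2/C=C(\C)CC/C=C(/C(=O)OC)[C@@H]1OC(C)=O | intermediate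
29 | CNP0291058.1, methyl (1(10)E,4E,6R,7S,8S,9S)-9-acetoxy-8-{[2-(hydroxymethyl)prop-2-enoyl]oxy}germacra-1(10),4,11(13)-trien-12,6-olid-14-oate | C=C(CO)C(=O)O[C@H]1[C@H]2C(=C)C(=O)O[C@@H]2/C=C(\C)CC/C=C(/C(=O)OC)[C@@H]1OC(C)=O | target

Total step count: 18 (steps 1–5 build the iodoenoate enal, steps 6–7 the bromide, steps 15–16 the side-chain acid).
Longest linear sequence: 14 steps (1–5, 8–14, 17, 18) from geranyl acetate.

Steps most likely to fail

Step 12 (ring closure). The process at risk is facial selection at C9: if the ring-forming addition follows the open-chain Felkin–Anh preference of the α-silyloxy aldehyde, C10 adds to the Re face and the 9R carbinol predominates. A second, smaller risk is loss of olefin geometry through an O-bound chromium allenoate form of 19. The fallback replaces direct stereocontrol in the C–C bond formation by correction at the ketone stage. It sets out from 18: the cyclisation product, the 9R epimer of 21 F1 (alone or mixed with 21), is oxidised with Dess–Martin periodinane (NaHCO3, CH2Cl2, 0 °C) to the C9 ketone F2, which is reduced at once with NaBH4/CeCl3·7H2O (MeOH/THF, −78 °C). For a ketone flanked by a non-chelating silyl ether, 1,2-delivery of hydride anti to the C8–O bond (Felkin–Anh) leads to the 8,9-syn carbinol, the sense opposite to that of carbon addition to the aldehyde. CeCl3 keeps the reduction 1,2 and suppresses conjugate reduction of the enoate and of the exo-methylene lactone. The sequence returns to the route at 21.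

Step 8 (allylation and lactonisation). The process at risk is π-facial discrimination at C7 by the dioxolane stereocentre: the aldehyde may bond anti to the C8–O bond instead of anti to the C8–C9 bond, which would give the lactone with C6 and C7 inverted relative to C8. The fallback keeps the same bond construction but takes C8 from the other enantiomer of the chiral pool and inverts it afterwards. It sets out from 7 and 9:
- Commercial (S)-2,3-O-isopropylideneglyceraldehyde and 9 give, under the conditions of steps 6 and 7, the enantiomeric Morita–Baylis–Hillman adduct F3 and the enantiomeric bromide F4.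
- Coupling of F4 with 7 (CrCl2, THF), with the reversed facial sense, would give the 8-epimer of 14 F5 (6R,7S,8R), correct at C6 and C7.
- Aqueous AcOH gives the 8-epimer of 15 F6.
- TESCl in pyridine/CH2Cl2 at −20 °C silylates the primary hydroxyl only, giving the 9-O-TES 8R alcohol F7.
- Mitsunobu reaction with chloroacetic acid (PPh3, diisopropyl azodicarboxylate, toluene, 0 °C → rt) inverts C8 to the 8S chloroacetate F8.
- Thiourea/NaHCO3 in EtOH removes the chloroacetyl group under neutral conditions to give the 9-O-TES 8S alcohol F9.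
- TESOTf/2,6-lutidine returns to the route at 16.

Step 11 (unmasking of the C9 aldehyde). The processes at risk are incomplete differentiation of the primary and secondary silyl ethers by the chlorosulfonium reagent, and epimerisation at C8 of the α-silyloxy aldehyde on contact with the amine base. The fallback separates deprotection from oxidation and avoids the amine. It sets out from 16: buffered HF·pyridine (pyridine, THF, −20 → 0 °C) cleaves the primary TES ether selectively to the 8-O-TES primary alcohol F10, and Dess–Martin periodinane with NaHCO3 (CH2Cl2, 0 °C) oxidises it to the aldehyde, returning to the route at 18.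

Further compounds
F1 | step 12 | 9R epimer of 21, methyl (1(10)E,4E,6R,7S,8S,9R)-9-hydroxy-8-(triethylsilyloxy)germacra-1(10),4,11(13)-trien-12,6-olid-14-oate | CC[Si](CC)(CC)O[C@H]1[C@H]2C(=C)C(=O)O[C@@H]2/C=C(\C)CC/C=C(/C(=O)OC)[C@H]1O
F2 | step 12 | C9 ketone, methyl (1(10)E,4E,6R,7S,8S)-9-oxo-8-(triethylsilyloxy)germacra-1(10),4,11(13)-trien-12,6-olid-14-oate | CC[Si](CC)(CC)O[C@H]1[C@H]2C(=C)C(=O)O[C@@H]2/C=C(\C)CC/C=C(/C(=O)OC)C1=O
F3 | step 8 | enantiomeric Morita–Baylis–Hillman adduct, methyl 2-{[(4S)-2,2-dimethyl-1,3-dioxolan-4-yl](hydroxy)methyl}prop-2-enoate (both carbinol epimers) | C=C(C(=O)OC)C(O)[C@@H]1COC(C)(C)O1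
F4 | step 8 | enantiomeric bromide, methyl (2Z)-2-(bromomethyl)-3-[(4R)-2,2-dimethyl-1,3-dioxolan-4-yl]prop-2-enoate | COC(=O)/C(CBr)=C/[C@@H]1COC(C)(C)O1
F5 | step 8 | 8-epimer of 14 (6R,7S,8R), methyl (2Z,6E)-7-{(2R,3S)-3-[(4R)-2,2-dimethyl-1,3-dioxolan-4-yl]-4-methylidene-5-oxooxolan-2-yl}-2-iodo-6-methylhepta-2,6-dienoate | CC1(C)OC[C@H](O1)[C@H]1C(=C)C(=O)O[C@@H]1/C=C(\C)CC/C=C(\I)C(=O)OC
F6 | step 8 | 8-epimer of 15, the (1R)-1,2-dihydroxyethyl lactone | OC[C@H](O)[C@H]1C(=C)C(=O)O[C@@H]1/C=C(\C)CC/C=C(\I)C(=O)OC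
F7 | step 8 | 9-O-TES 8R alcohol, the (1R)-1-hydroxy-2-(triethylsilyloxy)ethyl lactone | CC[Si](CC)(CC)OC[C@H](O)[C@H]1C(=C)C(=O)O[C@@H]1/C=C(\C)CC/C=C(\I)C(=O)OC
F8 | step 8 | 8S chloroacetate, the (1S)-1-(chloroacetoxy)-2-(triethylsilyloxy)ethyl lactone | CC[Si](CC)(CC)OC[C@@H](OC(=O)CCl)[C@H]1C(=C)C(=O)O[C@@H]1/C=C(\C)CC/C=C(\I)C(=O)OC
F9 | step 8 | 9-O-TES 8S alcohol, the (1S)-1-hydroxy-2-(triethylsilyloxy)ethyl lactone | CC[Si](CC)(CC)OC[C@@H](O)[C@H]1C(=C)C(=O)O[C@@H]1/C=C(\C)CC/C=C(\I)C(=O)OC
F10 | step 11 | 8-O-TES primary alcohol, the (1S)-2-hydroxy-1-(triethylsilyloxy)ethyl lactone | OC[C@@H](O[Si](CC)(CC)CC)[C@H]1C(=C)C(=O)O[C@@H]1/C=C(\C)CC/C=C(\I)C(=O)OC
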